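**Strategy.** Ring C is read as a benzo-fused dihydropyranone: its C4 ketone makes C3 an enolate carbon in aldol relationship to C2–O1 and, through C4a, makes C8a of ring A an electrophile. The route therefore disconnects C2–C3 and O1–C8a together. A trimethylsilyl enol ether of a 2-fluoroaryl α-(methoxymethoxy) ketone, carrying the complete ring A (5-OMe, 7-OMe, 8-prenyl), and MOM-protected vanillin are joined under a chiral ammonium bifluoride: aldol addition forms C2–C3 and sets C2, then the aldolate oxygen displaces the ortho fluorine to close ring C, the liberated fluoride carrying the chain. Chelation-controlled 5-O-demethylation and acidic MOM removal finish the synthesis.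

Key step: step 7

Assumption: the target is the (2R,3R)-trans-dihydroflavonol that the SMILES specifies. The sense of induction of the cinchona ammonium ion pair in step 7 cannot be predicted with certainty; the cinchonidinium series is written, and the pseudo-enantiomeric cinchoninium salt would be taken if attack on the Si face of the aldehyde is not the favoured one.

**Step 1**
Reactants: 1 1-fluoro-3,5-dimethoxybenzene; 2 prenyl bromide (1-bromo-3-methylbut-2-ene)
Product: 4 1-fluoro-3,5-dimethoxy-2-(3-methylbut-2-en-1-yl)benzene, via aryllithium 3 (not isolated)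
Conditions: LiTMP (lithium 2,2,6,6-tetramethylpiperidide, from the amine and n-BuLi), THF, −78 °C; CuBr·SMe2 (10 mol %), then 2, −78 → −40 °C; aq NH4Cl
Reagents that add atoms: none
Why: Directed ortho-metalation under acidity control, in which the amide base removes the ring proton flanked by F and OMe and not the one between the two OMe groups, followed by copper-catalysed SN2 allylation at the CH2 terminus of prenyl bromide, the cold temperature preventing loss of LiF to an aryne.

**Step 2**
Reactants: 5 methyl glycolate
Product: 6 methyl 2-(methoxymethoxy)acetate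
Conditions: MOMCl, i-Pr2NEt, CH2Cl2, 0 °C → rt
Reagents that add atoms: chloromethyl methyl ether (MOMCl), COCCl
Why: O-alkylation of the primary alcohol by the reactive α-chloro ether under amine base (MOM protection), with no stereocentre involved.

**Step 3**
Reactants: 6 methyl 2-(methoxymethoxy)acetate
Product: 7 2-(methoxymethoxy)-1-(morpholin-4-yl)ethan-1-one
Conditions: morpholine (neat, excess), 70 °C
Reagents that add atoms: morpholine, C1COCCN1
Why: Aminolysis of an α-alkoxy-activated methyl ester by a nucleophilic secondary amine gives the morpholine amide, an acylating agent that stops at the ketone stage with organolithiums.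

**Step 4**
Reactants: 4 1-fluoro-3,5-dimethoxy-2-(3-methylbut-2-en-1-yl)benzene; 7 2-(methoxymethoxy)-1-(morpholin-4-yl)ethan-1-one
Product: 9 1-[2-fluoro-4,6-dimethoxy-3-(3-methylbut-2-en-1-yl)phenyl]-2-(methoxymethoxy)ethan-1-one, via aryllithium 8 (not isolated)
Conditions: LiTMP (from the amine and n-BuLi), THF, −78 °C; then 7, −78 °C; aq NH4Cl at −78 °C
Reagents that add atoms: none
Why: A second acidity-controlled ortho-metalation at the only remaining proton next to fluorine, then acyl transfer from the chelating morpholine amide, whose tetrahedral adduct survives until the quench and so gives the ketone without over-addition.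

**Step 5**
Reactants: 9 1-[2-fluoro-4,6-dimethoxy-3-(3-methylbut-2-en-1-yl)phenyl]-2-(methoxymethoxy)ethan-1-one
Product: 11 (Z)-[1-[2-fluoro-4,6-dimethoxy-3-(3-methylbut-2-en-1-yl)phenyl]-2-(methoxymethoxy)ethenyl]oxy-trimethylsilane, via lithium enolate 10 (not isolated)
Conditions: LiN(SiMe3)2, Me3SiCl, THF, −78 °C; pentane, filtration, used crude
Reagents that add atoms: chlorotrimethylsilane, C[Si](C)(C)Cl
Why: Kinetic enolisation gives the Z enolate through a lithium chelate between the enolate oxygen and the MOM oxygen, and O-silylation traps it as the silyl enol ether.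

**Step 6**
Reactants: 12 vanillin
Product: 13 3-methoxy-4-(methoxymethoxy)benzaldehyde
Conditions: MOMCl, i-Pr2NEt, CH2Cl2, 0 °C → rt
Reagents that add atoms: chloromethyl methyl ether (MOMCl), COCCl
Why: MOM protection of the phenol, which blocks phenoxide formation in step 7 and later keeps the para-hydroxybenzyl position C2 from ionising.

**Step 7**
Reactants: 11 (Z)-silyl enol ether; 13 3-methoxy-4-(methoxymethoxy)benzaldehyde
Product: 16 (2R,3R)-5,7-dimethoxy-2-[3-methoxy-4-(methoxymethoxy)phenyl]-3-(methoxymethoxy)-8-(3-methylbut-2-en-1-yl)-2,3-dihydro-4H-chromen-4-one, via ammonium enolate 14 (not isolated), via aldolate 15 (not isolated)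
Conditions: O-allyl-N-(9-anthracenylmethyl)cinchonidinium hydrogen difluoride (10 mol %), 4 Å molecular sieves, THF, −50 °C → 20 °C; AcOH quench
Reagents that add atoms: none
Why: Proposed new method: bifluoride removes the silyl group of 11 to give the chiral ammonium enolate 14, whose C3 adds to the Si face of aldehyde 13 inside the contact ion pair (C2–C3 bond, aldolate 15), and the C2 alkoxide then attacks C8a of the vinylogous acyl fluoride F–C8a=C4a–C4=O by addition–elimination (O1–C8a bond), the expelled fluoride desilylating the next molecule of 11 (or any O-silylated 15) so that Me3SiF is the only by-product. The closest known reaction types are the cinchona ammonium bifluoride-catalysed Mukaiyama aldol of α-alkoxy aryl ketone enol silanes and the stepwise aldol–cyclisation annulation of 1-alkoxy-3-silyloxybutadienes with aldehydes to dihydropyranones, extended here by the known intramolecular SNAr of β-alkoxides onto 2-fluoroaryl ketones. Ring C closes in a 6-endo-trig conjugate addition of the alkoxide to C8a followed by loss of fluoride. C2 (R) is controlled by the catalyst cation, which shields the Re face of the aldehyde in the ion-paired open transition state; C3 (R) follows from the aldol diastereoselection and, because H3 is acidic next to the C4 ketone, from equilibration under the fluoride-basic conditions to the trans arrangement with the aryl and OMOM groups both equatorial. The step needs ring closure at the C–F carbon and not at the C–OMe carbon that is also ortho to the ketone, which the far higher electrophilicity of the C–F site and the nucleofugality of fluoride secure, and it needs cyclisation to outrun retro-aldol and β-elimination, for which the six-membered transition state, the low temperature and the absence of any stoichiometric base are relied on.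

**Step 8**
Reactants: 16 (2R,3R)-5,7-dimethoxy bis-MOM flavanonol
Product: 17 (2R,3R)-5-hydroxy-7-methoxy-2-[3-methoxy-4-(methoxymethoxy)phenyl]-3-(methoxymethoxy)-8-(3-methylbut-2-en-1-yl)-2,3-dihydro-4H-chromen-4-one
Conditions: MgI2·OEt2, THF, 50 °C; aq NH4Cl
Reagents that add atoms: none
Why: Chelation-controlled ether cleavage, in which magnesium bound between C4=O and the peri 5-OMe lets iodide remove only that methyl group by SN2, a reaction type established on 5-methoxy-8-prenylflavanones, while the 7- and 3'-methyl ethers and the prenyl group stay untouched and any partial MOM loss is inconsequential because step 9 removes both MOM groups.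

**Step 9**
Reactants: 17 (2R,3R)-5-hydroxy bis-MOM flavanonol
Product: 18 (2R,3R)-3,5-dihydroxy-2-(4-hydroxy-3-methoxyphenyl)-7-methoxy-8-(3-methylbut-2-en-1-yl)-2,3-dihydro-4H-chromen-4-one (CNP0195184.1)
Conditions: HCl (1 M), MeOH, 40 °C
Reagents that add atoms: none
Why: Acid-catalysed acetal exchange with methanol removes both MOM ethers; the prenyl group has no free neighbouring hydroxyl to cyclise onto (its neighbours are O1 and 7-OMe), and any enolisation at C3 can only reinforce the trans isomer with the 3-OH equatorial and hydrogen-bonded to C4=O.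

**Compound list**
1 | 1-fluoro-3,5-dimethoxybenzene | COc1cc(F)cc(OC)c1 | starting material
2 | prenyl bromide (1-bromo-3-methylbut-2-ene) | CC(C)=CCBr | starting material
3 | (2-fluoro-4,6-dimethoxyphenyl)lithium | [Li]c1c(F)cc(OC)cc1OC | intermediate
4 | 1-fluoro-3,5-dimethoxy-2-(3-methylbut-2-en-1-yl)benzene | COc1cc(F)c(CC=C(C)C)c(OC)c1 | intermediate
5 | methyl glycolate | COC(=O)CO | starting material
6 | methyl 2-(methoxymethoxy)acetate | COCOCC(=O)OC | intermediate
7 | 2-(methoxymethoxy)-1-(morpholin-4-yl)ethan-1-one | COCOCC(=O)N1CCOCC1 | intermediate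
8 | [2-fluoro-4,6-dimethoxy-3-(3-methylbut-2-en-1-yl)phenyl]lithium | [Li]c1c(F)c(CC=C(C)C)c(OC)cc1OC | intermediate
9 | 1-[2-fluoro-4,6-dimethoxy-3-(3-methylbut-2-en-1-yl)phenyl]-2-(methoxymethoxy)ethan-1-one | COCOCC(=O)c1c(F)c(CC=C(C)C)c(OC)cc1OC | intermediate
10 | lithium (Z)-enolate of 9 | COCO/C=C(\O[Li])c1c(F)c(CC=C(C)C)c(OC)cc1OC | intermediate
11 | (Z)-[1-[2-fluoro-4,6-dimethoxy-3-(3-methylbut-2-en-1-yl)phenyl]-2-(methoxymethoxy)ethenyl]oxy-trimethylsilane | COCO/C=C(\O[Si](C)(C)C)c1c(F)c(CC=C(C)C)c(OC)cc1OC | intermediate
12 | vanillin | COc1cc(C=O)ccc1O | starting material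
13 | 3-methoxy-4-(methoxymethoxy)benzaldehyde | COCOc1ccc(C=O)cc1OC | intermediate
14 | (Z)-enolate of 9, anion of the chiral ammonium ion pair | COCO/C=C(\[O-])c1c(F)c(CC=C(C)C)c(OC)cc1OC | intermediate
15 | (2R,3R)-1-[2-fluoro-4,6-dimethoxy-3-(3-methylbut-2-en-1-yl)phenyl]-3-[3-methoxy-4-(methoxymethoxy)phenyl]-2-(methoxymethoxy)-3-oxidopropan-1-one, anion of the ammonium ion pair | COc1cc([C@@H]([O-])[C@@H](OCOC)C(=O)c2c(F)c(CC=C(C)C)c(OC)cc2OC)ccc1OCOC | intermediate
16 | (2R,3R)-5,7-dimethoxy-2-[3-methoxy-4-(methoxymethoxy)phenyl]-3-(methoxymethoxy)-8-(3-methylbut-2-en-1-yl)-2,3-dihydro-4H-chromen-4-one | COc1cc([C@H]2Oc3c(CC=C(C)C)c(OC)cc(OC)c3C(=O)[C@@H]2OCOC)ccc1OCOC | intermediate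
17 | (2R,3R)-5-hydroxy-7-methoxy-2-[3-methoxy-4-(methoxymethoxy)phenyl]-3-(methoxymethoxy)-8-(3-methylbut-2-en-1-yl)-2,3-dihydro-4H-chromen-4-one | COc1cc([C@H]2Oc3c(CC=C(C)C)c(OC)cc(O)c3C(=O)[C@@H]2OCOC)ccc1OCOC | intermediate
18 | (2R,3R)-3,5-dihydroxy-2-(4-hydroxy-3-methoxyphenyl)-7-methoxy-8-(3-methylbut-2-en-1-yl)-2,3-dihydro-4H-chromen-4-one | COc1cc([C@H]2Oc3c(CC=C(C)C)c(OC)cc(O)c3C(=O)[C@@H]2O)ccc1O | target

**Step count.** Total: 9 steps. Longest linear sequence: 7 steps (2, 3, 4, 5, 7, 8, 9), counted from methyl glycolate 5.

**Steps most likely to fail**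

Step 7. The free aldolate may revert by retro-aldol and re-add without catalyst control, eroding enantiomeric purity. Fluoride displacement on the electron-rich, twisted aryl ketone may be slow. The product may ring-open by β-elimination of the aryloxide from its C3 enolate, with loss of C2 integrity. The fallback uses known chemistry, sets out from ketone 9 and aldehyde 13 and comes back at 16. The lithium enolate of 9 (LiN(i-Pr)2, THF, −78 °C) is added to 13 and quenched cold to give the racemic aldol adduct F1 as a diastereomer mixture. DMP oxidation gives the 2-(methoxymethoxy)-1,3-diketone F2. Asymmetric transfer hydrogenation with dynamic kinetic resolution (RuCl(p-cymene)[(S,S)-TsDPEN], HCO2H/Et3N) should reduce only the unhindered ring B ketone, the ring A ketone being shielded by its two ortho substituents, and give the (3R)-carbinol F3 while the acidic central carbon equilibrates; the mirror-image catalyst would be used if the R carbinol is not the one formed. KOt-Bu in THF at 0 °C then closes ring C by intramolecular SNAr and equilibrates C3 to give 16.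

Step 4. The base may deprotonate the benzylic–allylic CH2 of the prenyl group instead of the ring, the aryllithium may lose LiF to an aryne, or the hindered aryllithium may abstract a proton from the amide instead of acylating. The fallback sets out from 4 and comes back at 9 by electrophilic substitution instead of metalation. Vilsmeier–Haack formylation (POCl3, DMF) at the position para to one methoxy and ortho to the other gives 2-fluoro-4,6-dimethoxy-3-(3-methylbut-2-en-1-yl)benzaldehyde F4. Addition of LiCH2OMOM (from Bu3SnCH2OMOM and n-BuLi, THF, −78 °C) gives the racemic 1-aryl-2-(methoxymethoxy)ethanol F5, and DMP oxidation gives 9.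

Step 8. The Lewis acid may assist ring opening at C2 with loss of configuration, iodide or HI may add to the prenyl double bond during the warm reaction, and MOM loss may be partial and uncontrolled. The fallback moves the demethylation ahead of the stereocentres, sets out from 9 and comes back at 18. MgI2·OEt2 in THF cleaves the methoxy ortho to the ketone at the achiral stage to give the 6-hydroxy ketone F6. MOMCl/i-Pr2NEt gives the 6-(methoxymethoxy) ketone F7, which also repairs any α-MOM loss. LiN(SiMe3)2/Me3SiCl gives the (Z)-silyl enol ether F8. The annulation of step 7 with 13 gives the tris-MOM flavanonol F9, and HCl/MeOH under the conditions of step 9 liberates 18 directly.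

**Further compounds**
F1 | step 7 | 1-[2-fluoro-4,6-dimethoxy-3-(3-methylbut-2-en-1-yl)phenyl]-3-hydroxy-3-[3-methoxy-4-(methoxymethoxy)phenyl]-2-(methoxymethoxy)propan-1-one, racemic diastereomer mixture | COc1cc(C(O)C(OCOC)C(=O)c2c(F)c(CC=C(C)C)c(OC)cc2OC)ccc1OCOC
F2 | step 7 | 1-[2-fluoro-4,6-dimethoxy-3-(3-methylbut-2-en-1-yl)phenyl]-3-[3-methoxy-4-(methoxymethoxy)phenyl]-2-(methoxymethoxy)propane-1,3-dione | COc1cc(C(=O)C(OCOC)C(=O)c2c(F)c(CC=C(C)C)c(OC)cc2OC)ccc1OCOC
F3 | step 7 | (3R)-1-[2-fluoro-4,6-dimethoxy-3-(3-methylbut-2-en-1-yl)phenyl]-3-hydroxy-3-[3-methoxy-4-(methoxymethoxy)phenyl]-2-(methoxymethoxy)propan-1-one, C2 epimers | COc1cc([C@@H](O)C(OCOC)C(=O)c2c(F)c(CC=C(C)C)c(OC)cc2OC)ccc1OCOC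
F4 | step 4 | 2-fluoro-4,6-dimethoxy-3-(3-methylbut-2-en-1-yl)benzaldehyde | COc1cc(OC)c(CC=C(C)C)c(F)c1C=O
F5 | step 4 | 1-[2-fluoro-4,6-dimethoxy-3-(3-methylbut-2-en-1-yl)phenyl]-2-(methoxymethoxy)ethan-1-ol, racemic | COCOCC(O)c1c(F)c(CC=C(C)C)c(OC)cc1OC
F6 | step 8 | 1-[2-fluoro-6-hydroxy-4-methoxy-3-(3-methylbut-2-en-1-yl)phenyl]-2-(methoxymethoxy)ethan-1-one | COCOCC(=O)c1c(F)c(CC=C(C)C)c(OC)cc1O
F7 | step 8 | 1-[2-fluoro-4-methoxy-6-(methoxymethoxy)-3-(3-methylbut-2-en-1-yl)phenyl]-2-(methoxymethoxy)ethan-1-one | COCOCC(=O)c1c(F)c(CC=C(C)C)c(OC)cc1OCOC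
F8 | step 8 | (Z)-[1-[2-fluoro-4-methoxy-6-(methoxymethoxy)-3-(3-methylbut-2-en-1-yl)phenyl]-2-(methoxymethoxy)ethenyl]oxy-trimethylsilane | COCO/C=C(\O[Si](C)(C)C)c1c(F)c(CC=C(C)C)c(OC)cc1OCOC
F9 | step 8 | (2R,3R)-7-methoxy-2-[3-methoxy-4-(methoxymethoxy)phenyl]-3,5-bis(methoxymethoxy)-8-(3-methylbut-2-en-1-yl)-2,3-dihydro-4H-chromen-4-one | COc1cc([C@H]2Oc3c(CC=C(C)C)c(OC)cc(OCOC)c3C(=O)[C@@H]2OCOC)ccc1OCOC
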